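**Plan**
1. Retrosynthesis: cut first the bond between C3 of the benzene-1,2-diol ring and the neighbouring CH2 of the ethylene bridge (B-alkyl Suzuki–Miyaura coupling). Then cut the C6–vinyl bond, C3=C4 of the pyran ring (ring-closing metathesis), O1–C8a (SNAr), and trace the tertiary carbinol back to geraniol.
2. Forward: geraniol → epoxide → epoxy iodide → (S)-linalool → E-allylic oxidation and silylation (side chain complete) → aryl ether → styrene → pyran ring closed (the only ring made; both benzene rings are bought) → 6-vinylchromene → union with the catechol ring → global desilylation.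
3. Enabling feature: the vinyl group on C6 is the only monosubstituted alkene and lies para to O1. The C3=C4 alkene of the pyran ring is shielded by quaternary C2 and the side-chain C=C is trisubstituted, so 9-BBN should hydroborate C6–CH=CH2 alone. The primary alkylborane then carries the whole chromene half onto the catechol carbon.
4. Stereochemistry: C2 (S) is C3 of (2S,3S)-2,3-epoxygeraniol (Sharpless epoxidation, L-(+)-tartrate), and its C–O bond is never broken afterwards. The E side-chain alkene comes from E-selective SeO2 oxidation.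

Key step: step 11

Remark: (S)-linalool of high enantiomeric purity is not relied on as a purchasable material, so the carbinol centre is built from geraniol.

**Step 1**
Reactants: 1 geraniol
Product: 2 (2S,3S)-2,3-epoxygeraniol, [(2S,3S)-3-methyl-3-(4-methylpent-3-en-1-yl)oxiran-2-yl]methanol
Conditions: Ti(OiPr)4 (5 mol %), L-(+)-diethyl tartrate (7 mol %), t-BuOOH (anhydrous, 2 equiv), 4 Å molecular sieves, CH2Cl2, −20 °C
Reagents that add atoms: tert-butyl hydroperoxide, CC(C)(C)OO
Why: Sharpless asymmetric epoxidation: the titanium–L-(+)-tartrate complex binds the allylic hydroxyl and delivers oxygen to one face of the E-configured C2=C3 alkene only, which should set C2 and C3 as (2S,3S) by reagent control and leave the remote C6=C7 alkene untouched.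

**Step 2**
Reactants: 2 (2S,3S)-2,3-epoxygeraniol
Product: 3 (2R,3S)-2-(iodomethyl)-3-methyl-3-(4-methylpent-3-en-1-yl)oxirane
Conditions: PPh3, I2, imidazole, CH2Cl2, 0 °C
Reagents that add atoms: iodine, II
Why: Appel-type iodination of the primary alcohol through its alkoxyphosphonium salt runs under imidazole buffering, so the acid-sensitive epoxide and both stereocenters should survive (the descriptor of the CH carbon becomes R only because CH2I outranks the ring carbon).

**Step 3**
Reactants: 3 (2R,3S)-2-(iodomethyl)-3-methyl-3-(4-methylpent-3-en-1-yl)oxirane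
Product: 4 (S)-linalool, (3S)-3,7-dimethylocta-1,6-dien-3-ol
Conditions: Zn dust, EtOH, reflux; aq. NH4Cl work-up
Reagents that add atoms: none
Why: Zinc inserts into the C–I bond and the β-oxido organozinc undergoes reductive β-elimination that opens the epoxide (the known reductive opening of 2,3-epoxy halides), which turns the quaternary epoxide carbon into the tertiary allylic carbinol without breaking its C–O bond, hence with retention as (S).

**Step 4**
Reactants: 4 (S)-linalool
Product: 5 (2E,6S)-2,6-dimethylocta-2,7-diene-1,6-diol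
Conditions: SeO2 (0.3 equiv), t-BuOOH (3 equiv), salicylic acid (cat.), CH2Cl2, rt; then NaBH4, MeOH, 0 °C (returns any over-oxidised enal to 5)
Reagents that add atoms: selenium dioxide, O=[Se]=O (catalytic oxygen carrier); tert-butyl hydroperoxide, CC(C)(C)OO (terminal oxidant)
Why: Riley allylic oxidation (ene reaction with SeO2, then [2,3]-sigmatropic shift) attacks the trisubstituted alkene at its E-methyl group and should give the (E)-allylic alcohol, the vinyl group having no allylic hydrogen and the stereocenter being untouched.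

**Step 5**
Reactants: 5 (2E,6S)-2,6-dimethylocta-2,7-diene-1,6-diol
Product: 6 (3S,6E)-8-[(tert-butyldimethylsilyl)oxy]-3,7-dimethylocta-1,6-dien-3-ol
Conditions: TBSCl (1.05 equiv), imidazole, CH2Cl2, 0 °C
Reagents that add atoms: tert-butyldimethylsilyl chloride, CC(C)(C)[Si](C)(C)Cl
Why: Silylation of the primary allylic hydroxyl is far faster than that of the hindered tertiary one, so one equivalent of the silyl chloride should give the mono-ether.

**Step 6**
Reactants: 6 (3S,6E)-8-[(tert-butyldimethylsilyl)oxy]-3,7-dimethylocta-1,6-dien-3-ol; 7 5-bromo-2-fluorobenzaldehyde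
Product: 9 5-bromo-2-{[(3S,6E)-8-[(tert-butyldimethylsilyl)oxy]-3,7-dimethylocta-1,6-dien-3-yl]oxy}benzaldehyde, via potassium alkoxide 8 (not isolated)
Conditions: KN(SiMe3)2 (0.98 equiv), THF, 0 °C; then 7, DMF, 0 °C → rt; chromatography on Et3N-deactivated silica
Reagents that add atoms: none
Why: Nucleophilic aromatic substitution (addition–elimination through a Meisenheimer adduct) of the fluoride activated by the ortho-formyl group forms the O–aryl bond without touching the carbinol C–O bond, so the (S) center should be carried over unchanged.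

**Step 7**
Reactants: 9 5-bromo-2-{[(3S,6E)-8-[(tert-butyldimethylsilyl)oxy]-3,7-dimethylocta-1,6-dien-3-yl]oxy}benzaldehyde
Product: 10 4-bromo-2-ethenyl-1-{[(3S,6E)-8-[(tert-butyldimethylsilyl)oxy]-3,7-dimethylocta-1,6-dien-3-yl]oxy}benzene
Conditions: Ph3PCH3Br, KOtBu, THF, 0 °C → rt
Reagents that add atoms: methyltriphenylphosphonium bromide, C[P+](c1ccccc1)(c1ccccc1)c1ccccc1.[Br-]
Why: Wittig methylenation of the non-enolisable aryl aldehyde by the unstabilised ylide should give the styrene under basic conditions that leave the tertiary allylic aryl ether and the silyl ether intact.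

**Step 8**
Reactants: 10 4-bromo-2-ethenyl-1-{[(3S,6E)-8-[(tert-butyldimethylsilyl)oxy]-3,7-dimethylocta-1,6-dien-3-yl]oxy}benzene
Product: 11 (2S)-6-bromo-2-{(3E)-5-[(tert-butyldimethylsilyl)oxy]-4-methylpent-3-en-1-yl}-2-methyl-2H-chromene
Conditions: second-generation Grubbs catalyst, RuCl2(=CHPh)(PCy3)(1,3-dimesitylimidazolidin-2-ylidene) (5 mol %), CH2Cl2 (5 mM), 40 °C, dark
Reagents that add atoms: none
Why: Ring-closing metathesis between the two monosubstituted alkenes closes the six-membered pyran ring at C3=C4 with loss of ethylene, the trisubstituted silyloxymethyl-bearing side-chain alkene being much less reactive, and no bond to the quaternary carbon is broken, so C2 should stay (S).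

**Step 9**
Reactants: 11 (2S)-6-bromo-2-{(3E)-5-[(tert-butyldimethylsilyl)oxy]-4-methylpent-3-en-1-yl}-2-methyl-2H-chromene
Product: 12 (2S)-2-{(3E)-5-[(tert-butyldimethylsilyl)oxy]-4-methylpent-3-en-1-yl}-6-ethenyl-2-methyl-2H-chromene
Conditions: CH2=CHBF3K, PdCl2(dppf)·CH2Cl2 (3 mol %), Cs2CO3, THF/H2O (9:1), 70 °C, dark
Reagents that add atoms: potassium vinyltrifluoroborate, C=C[B-](F)(F)F.[K+]
Why: Suzuki–Miyaura coupling of the aryl bromide with the vinyltrifluoroborate should install the C6 vinyl group, oxidative addition occurring only at C–Br while the stereocenter is a spectator.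

**Step 10**
Reactants: 13 3-bromocatechol (3-bromobenzene-1,2-diol)
Product: 14 1-bromo-2,3-bis[(tert-butyldimethylsilyl)oxy]benzene
Conditions: TBSCl (2.5 equiv), imidazole, DMF, rt
Reagents that add atoms: tert-butyldimethylsilyl chloride, CC(C)(C)[Si](C)(C)Cl
Why: Imidazole-promoted silylation of both phenolic hydroxyls masks the catechol as a fluoride-labile bis-silyl ether that cannot chelate boron or palladium in the coupling.

**Step 11**
Reactants: 12 (2S)-2-{(3E)-5-[(tert-butyldimethylsilyl)oxy]-4-methylpent-3-en-1-yl}-6-ethenyl-2-methyl-2H-chromene; 14 1-bromo-2,3-bis[(tert-butyldimethylsilyl)oxy]benzene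
Product: 16 (2S)-6-{2-[2,3-bis[(tert-butyldimethylsilyl)oxy]phenyl]ethyl}-2-{(3E)-5-[(tert-butyldimethylsilyl)oxy]-4-methylpent-3-en-1-yl}-2-methyl-2H-chromene, via alkylborane 15 (not isolated)
Conditions: 9-BBN (9-borabicyclo[3.3.1]nonane, 0.5 M in THF, 1.15 equiv), 0 °C → rt; then 14 (1.2 equiv), Pd(OAc)2 (4 mol %), SPhos (8 mol %), 3 M aq. K3PO4 (3 equiv), THF, 50 °C, dark
Reagents that add atoms: none
Why: 9-BBN adds its B–H bond syn and anti-Markovnikov across the C6 vinyl group to give the primary alkylborane 15, which phosphate and water convert into a borate; zerovalent palladium (from Pd(OAc)2 and SPhos) inserts into the C–Br bond of 14, the primary alkyl group passes from boron to divalent palladium with retention, and reductive elimination forms the aryl–CH2 bond. The closest known reaction type is the B-alkyl Suzuki–Miyaura coupling of 9-BBN adducts of styrenes with ortho-substituted aryl bromides. No ring is closed and no stereocenter is formed; C2 lies far from the reacting carbon and should keep its (S) configuration because no step of the cycle touches the O1–C2 bond. The step needs chemoselectivity among three alkenes, and the substrate secures it: the C6 vinyl group is the only monosubstituted alkene and is made electron-rich by the para oxygen O1, whereas the C3=C4 alkene of the pyran ring is 1,2-disubstituted, conjugated and flanked by quaternary C2, and the side-chain alkene is trisubstituted and carries the deactivating silyloxymethyl group. It also needs transfer of the primary alkyl group only (the two secondary B–C bonds of the 9-BBN cage do not migrate) and reductive elimination faster than β-hydride elimination, which the bulky electron-rich SPhos ligand provides.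

**Step 12**
Reactants: 16 (2S)-6-{2-[2,3-bis[(tert-butyldimethylsilyl)oxy]phenyl]ethyl}-2-{(3E)-5-[(tert-butyldimethylsilyl)oxy]-4-methylpent-3-en-1-yl}-2-methyl-2H-chromene
Product: 17 3-{2-[(2S)-2-[(3E)-5-hydroxy-4-methylpent-3-en-1-yl]-2-methyl-2H-chromen-6-yl]ethyl}benzene-1,2-diol (target)
Conditions: Bu4NF (4 equiv), AcOH (4 equiv), THF, 0 °C → rt, argon, dark; degassed pH 6 buffer work-up
Reagents that add atoms: none
Why: Fluoride-mediated desilylation (driven by the strong Si–F bond) should release both phenols and the primary alcohol, the acetic acid buffer keeping the medium near neutral so that the catechol is not oxidised and the acid- and light-sensitive chromene with its (S) center is untouched.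

**Compound list**
1 | geraniol, (2E)-3,7-dimethylocta-2,6-dien-1-ol | CC(C)=CCC/C(C)=C/CO | starting material
2 | (2S,3S)-2,3-epoxygeraniol, [(2S,3S)-3-methyl-3-(4-methylpent-3-en-1-yl)oxiran-2-yl]methanol | OC[C@@H]1O[C@@]1(C)CCC=C(C)C | intermediate
3 | (2R,3S)-2-(iodomethyl)-3-methyl-3-(4-methylpent-3-en-1-yl)oxirane | IC[C@@H]1O[C@@]1(C)CCC=C(C)C | intermediate
4 | (S)-linalool, (3S)-3,7-dimethylocta-1,6-dien-3-ol | C=C[C@@](C)(O)CCC=C(C)C | intermediate
5 | (2E,6S)-2,6-dimethylocta-2,7-diene-1,6-diol | C=C[C@@](C)(O)CC/C=C(\C)CO | intermediate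
6 | (3S,6E)-8-[(tert-butyldimethylsilyl)oxy]-3,7-dimethylocta-1,6-dien-3-ol | C=C[C@@](C)(O)CC/C=C(\C)CO[Si](C)(C)C(C)(C)C | intermediate
7 | 5-bromo-2-fluorobenzaldehyde | O=Cc1cc(Br)ccc1F | starting material
8 | potassium (3S,6E)-8-[(tert-butyldimethylsilyl)oxy]-3,7-dimethylocta-1,6-dien-3-olate (not isolated) | C=C[C@@](C)([O-])CC/C=C(\C)CO[Si](C)(C)C(C)(C)C.[K+] | intermediate
9 | 5-bromo-2-{[(3S,6E)-8-[(tert-butyldimethylsilyl)oxy]-3,7-dimethylocta-1,6-dien-3-yl]oxy}benzaldehyde | C=C[C@@](C)(Oc1ccc(Br)cc1C=O)CC/C=C(\C)CO[Si](C)(C)C(C)(C)C | intermediate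
10 | 4-bromo-2-ethenyl-1-{[(3S,6E)-8-[(tert-butyldimethylsilyl)oxy]-3,7-dimethylocta-1,6-dien-3-yl]oxy}benzene | C=C[C@@](C)(Oc1ccc(Br)cc1C=C)CC/C=C(\C)CO[Si](C)(C)C(C)(C)C | intermediate
11 | (2S)-6-bromo-2-{(3E)-5-[(tert-butyldimethylsilyl)oxy]-4-methylpent-3-en-1-yl}-2-methyl-2H-chromene | C/C(=C\CC[C@@]1(C)C=Cc2cc(Br)ccc2O1)CO[Si](C)(C)C(C)(C)C | intermediate
12 | (2S)-2-{(3E)-5-[(tert-butyldimethylsilyl)oxy]-4-methylpent-3-en-1-yl}-6-ethenyl-2-methyl-2H-chromene | C/C(=C\CC[C@@]1(C)C=Cc2cc(C=C)ccc2O1)CO[Si](C)(C)C(C)(C)C | intermediate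
13 | 3-bromocatechol, 3-bromobenzene-1,2-diol | Oc1cccc(Br)c1O | starting material
14 | 1-bromo-2,3-bis[(tert-butyldimethylsilyl)oxy]benzene | CC(C)(C)[Si](C)(C)Oc1cccc(Br)c1O[Si](C)(C)C(C)(C)C | intermediate
15 | 9-{2-[(2S)-2-{(3E)-5-[(tert-butyldimethylsilyl)oxy]-4-methylpent-3-en-1-yl}-2-methyl-2H-chromen-6-yl]ethyl}-9-borabicyclo[3.3.1]nonane (not isolated) | C/C(=C\CC[C@@]1(C)C=Cc2cc(CCB3C4CCCC3CCC4)ccc2O1)CO[Si](C)(C)C(C)(C)C | intermediate
16 | (2S)-6-{2-[2,3-bis[(tert-butyldimethylsilyl)oxy]phenyl]ethyl}-2-{(3E)-5-[(tert-butyldimethylsilyl)oxy]-4-methylpent-3-en-1-yl}-2-methyl-2H-chromene | C/C(=C\CC[C@@]1(C)C=Cc2cc(CCc3cccc(O[Si](C)(C)C(C)(C)C)c3O[Si](C)(C)C(C)(C)C)ccc2O1)CO[Si](C)(C)C(C)(C)C | intermediate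
17 | 3-{2-[(2S)-2-[(3E)-5-hydroxy-4-methylpent-3-en-1-yl]-2-methyl-2H-chromen-6-yl]ethyl}benzene-1,2-diol | C/C(=C\CC[C@@]1(C)C=Cc2cc(CCc3cccc(O)c3O)ccc2O1)CO | target

**Totals**
Total step count: 12. Longest linear sequence: 11 (steps 1–9, 11, 12); step 10 is a one-step side branch.

**Steps most likely to fail**

Step 8 (ring-closing metathesis). The ruthenium alkylidene may close onto the trisubstituted side-chain alkene instead (cyclopentene formation with loss of the side-chain terminus), or the catalyst may rest as a chelated ortho-alkoxybenzylidene so that the ring closure stalls. The fallback leaves metathesis and the aryl ether route altogether; it sets out from 6 and comes back at 12. A Heck reaction of the vinyl group of 6 with 1-bromo-4-chloro-2-iodobenzene (Pd(OAc)2, Bu4NCl, NaHCO3, DMF, 50 °C, selective for the C–I bond) should give (1E,3S,6E)-1-(2-bromo-5-chlorophenyl)-8-[(tert-butyldimethylsilyl)oxy]-3,7-dimethylocta-1,6-dien-3-ol F2. Visible-light triplet-sensitised E-to-Z isomerisation of the styrenyl alkene (fac-Ir(ppy)3, blue light, MeCN) should give the (1Z,3S,6E) isomer F3. Palladium-catalysed intramolecular C–O coupling of the tertiary alcohol with the ortho bromide (Pd(OAc)2, 2-(di-tert-butylphosphino)-1,1'-binaphthyl, Cs2CO3, toluene, 65 °C) then closes the pyran ring with the C–O bond of the carbinol intact, giving (2S)-2-{(3E)-5-[(tert-butyldimethylsilyl)oxy]-4-methylpent-3-en-1-yl}-6-chloro-2-methyl-2H-chromene F4. Suzuki–Miyaura vinylation of the aryl chloride (CH2=CHBF3K, Pd(OAc)2, SPhos, K2CO3, THF/H2O, 70 °C) returns to 12.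

Step 6 (SNAr). The tertiary alkoxide may add reversibly to the formyl group and displace the singly activated fluoride too slowly, and the tertiary allylic aryl ether may ionise on prolonged reaction or on silica. The fallback changes the activating group and the oxidation level; it sets out from 6 (through alkoxide 8) and comes back at 9. SNAr on 5-bromo-2-fluorobenzonitrile (THF, 0 °C → rt), whose nitrile activates strongly and cannot add the alkoxide, should give 5-bromo-2-{[(3S,6E)-8-[(tert-butyldimethylsilyl)oxy]-3,7-dimethylocta-1,6-dien-3-yl]oxy}benzonitrile F1. Partial reduction with iBu2AlH (toluene, −78 °C) and hydrolysis of the aldimine with aqueous potassium sodium tartrate should then give 9.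

Step 11 (key coupling). The aqueous base may strip the aryl silyl ethers, after which the catecholate binds boron and palladium; oxidative addition next to the silyloxy group may be slow; β-hydride elimination may compete. The fallback is a base-free Negishi coupling that forms the same bond; it sets out from 12 and comes back at 16. Hydroboration with 9-BBN (through 15) and oxidation with NaBO3·4H2O should give 2-[(2S)-2-{(3E)-5-[(tert-butyldimethylsilyl)oxy]-4-methylpent-3-en-1-yl}-2-methyl-2H-chromen-6-yl]ethan-1-ol F5. PPh3, I2 and imidazole convert it into (2S)-2-{(3E)-5-[(tert-butyldimethylsilyl)oxy]-4-methylpent-3-en-1-yl}-6-(2-iodoethyl)-2-methyl-2H-chromene F6. Zinc insertion (Zn dust, LiCl, THF, rt) gives the alkylzinc iodide {2-[(2S)-2-{(3E)-5-[(tert-butyldimethylsilyl)oxy]-4-methylpent-3-en-1-yl}-2-methyl-2H-chromen-6-yl]ethyl}zinc iodide F7. This is coupled with 14 (Pd(OAc)2, SPhos, THF, 40 °C, no base) to give 16.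

**Further compounds**
F1 | step 6 | 5-bromo-2-{[(3S,6E)-8-[(tert-butyldimethylsilyl)oxy]-3,7-dimethylocta-1,6-dien-3-yl]oxy}benzonitrile | C=C[C@@](C)(Oc1ccc(Br)cc1C#N)CC/C=C(\C)CO[Si](C)(C)C(C)(C)C
F2 | step 8 | (1E,3S,6E)-1-(2-bromo-5-chlorophenyl)-8-[(tert-butyldimethylsilyl)oxy]-3,7-dimethylocta-1,6-dien-3-ol | Brc1ccc(Cl)cc1/C=C/[C@@](C)(O)CC/C=C(\C)CO[Si](C)(C)C(C)(C)C
F3 | step 8 | (1Z,3S,6E)-1-(2-bromo-5-chlorophenyl)-8-[(tert-butyldimethylsilyl)oxy]-3,7-dimethylocta-1,6-dien-3-ol | Brc1ccc(Cl)cc1/C=C\[C@@](C)(O)CC/C=C(\C)CO[Si](C)(C)C(C)(C)C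
F4 | step 8 | (2S)-2-{(3E)-5-[(tert-butyldimethylsilyl)oxy]-4-methylpent-3-en-1-yl}-6-chloro-2-methyl-2H-chromene | C/C(=C\CC[C@@]1(C)C=Cc2cc(Cl)ccc2O1)CO[Si](C)(C)C(C)(C)C
F5 | step 11 | 2-[(2S)-2-{(3E)-5-[(tert-butyldimethylsilyl)oxy]-4-methylpent-3-en-1-yl}-2-methyl-2H-chromen-6-yl]ethan-1-ol | C/C(=C\CC[C@@]1(C)C=Cc2cc(CCO)ccc2O1)CO[Si](C)(C)C(C)(C)C
F6 | step 11 | (2S)-2-{(3E)-5-[(tert-butyldimethylsilyl)oxy]-4-methylpent-3-en-1-yl}-6-(2-iodoethyl)-2-methyl-2H-chromene | C/C(=C\CC[C@@]1(C)C=Cc2cc(CCI)ccc2O1)CO[Si](C)(C)C(C)(C)C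
F7 | step 11 | {2-[(2S)-2-{(3E)-5-[(tert-butyldimethylsilyl)oxy]-4-methylpent-3-en-1-yl}-2-methyl-2H-chromen-6-yl]ethyl}zinc iodide | C/C(=C\CC[C@@]1(C)C=Cc2cc(CC[Zn]I)ccc2O1)CO[Si](C)(C)C(C)(C)C
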